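All constants come from no measurement; no experiment stands behind them.

Take the leftover first: if every X went through X + E → J + Q (k1 = 5.25 /M/min), the charge would leave 1.00 mM of E, so X is the limiting reagent.

| flask | X | E | remark | time |
|---|---|---|---|---|
| dawn | 20 mM | 21.0 mM | one stirred flow tank at steady state, fed with the mixture as stated, mean residence time 4.0 min |  |
| midnight | 20 mM (fed, over 2.00 min) | 21.0 mM | all but X at the start; X goes in evenly over 2.00 min, the run ends at 4.0 min | 4.0 min |
| summer | 20 mM | 21.0 mM | everything together in a closed stirred flask, run for 4.0 min | 4.0 min |
| winter | 20 mM | 21.0 mM | one stirred flow tank at steady state, fed with the mixture as stated, mean residence time 40.0 min |  |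

    X + E → J + Q (k1 = 5.25 /M/min)
    X + Q → G (k2 = 3.77 /M/min)

- the stated concentrations are those of everything mixed, before any reaction; amounts are the same in each set-up
- the feed brings no volume worth counting
- run time (midnight): 4.0 min

- the set-up with the highest amount of J at the outlet or at the end, in percent of the X put in ("none" if the first two lie within 2 percentage points) (dawn / midnight / summer / winter / none)
- amount of J at the outlet or at the end, in percent of the X put in, dawn
- amount of J at the outlet or at the end, in percent of the X put in, midnight
- amount of J at the outlet or at the end, in percent of the X put in, summer
- amount of J at the outlet or at the end, in percent of the X put in, winter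

We carry one quantity, the E-clock, meaning the mean life of X against the first step at the starting cE: one over the first step's rate constant times 21.0 mM, which is 9.07 min. Set-ups are compared by how many clocks they hold. Winter holds 4.41 and dawn, midnight and summer each hold 0.441, so winter has ten times their count, and we commit to winter.

For its yield we go two ways. The first is pseudo-first-order: hold cE at 21.0 mM, and the tank turns a share n/(1+n) of X into J, with n the clock count, which gives 81.5%.

The second writes the tank balance with both reactants falling: cJ equals residence time times rate constant times cX times cE, with cX = 20 mM − cJ and cE = 21.0 mM − cJ. Its root is cJ = 12.7 mM, or 63.5% of the X put in.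

The two ways part, and the first one cheats: it keeps cE at 21.0 mM, while the second has it at 8.30 mM. The second way still leaves out X + Q → G, so we take 63.5% as the winter figure without that step.

The forecast also names winter, at 53.1%, which is lower than our figure, with 24.2% for dawn, 24.7% for midnight and 30.4% for summer, on the ground that “Long residence time wins clearly”.

The simulation gives winter at 53.1%, higher than summer at 30.4%, midnight at 24.7% and dawn at 24.2%. With X + Q → G struck out, the winter tank gives 63.5%, and with that step in place 22.5% of the X charged leaves winter as G. At 0.441 E-clocks, the dawn tank goes through the same second way to 25.1%, and the simulated dawn tank, with the step in place, delivers 24.2%.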